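The easy step is the count: 0.082 M of starting material stands against 0.107 M of second substrate, so starting material, the smaller charge, is the limiting reagent, and once converted it ends as target or isomer of the product.

| flask | starting material | second substrate | free enzyme | remark | time |
|---|---|---|---|---|---|
| maple | 0.082 M | 0.107 M | 28 µM | run made earlier |  |
| larch | 0.082 M | 0.107 M | 14 µM | run made earlier |  |
| elm | 0.082 M | 0.107 M | 56 µM | run made earlier |  |
| alpha | 0.082 M | 0.107 M (fed, over 25 min) | 28 µM | all else is in the flask from the start; the feed brings no volume worth counting | 40 min |
| theta | 0.082 M (fed, over 25 min) | 0.107 M | 28 µM | all else is in the flask from the start; the feed brings no volume worth counting | 40 min |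
| eta | 0.082 M (in portions, 4, over 25 min) | 0.107 M | 28 µM | first portion at the start, last at 25 min | 40 min |
| epsilon | 0.082 M | 0.107 M | 28 µM | everything together at the start | 40 min |

- maple (time / min: isomer of the product / %, target / %): 5.00: 26, 71; 15.0: 46, 51; 25.0: 47, 54; 40.0: 47, 52
- larch (time / min: isomer of the product / %, target / %): 2.50: 3, 36; 6.00: 10, 79; 15.0: 42, 59; 30.0: 49, 52
- elm (time / min: isomer of the product / %, target / %): 8.00: 45, 54; 15.0: 48, 49; 25.0: 50, 52; 30.0: 48, 54

(standard deviation of a reading: 2 percentage points)

- the flask that comes out highest in amount of isomer of the product, in percent of the starting material charged, or "all alike" when all lie within 1.5 percentage points (alpha / theta / eta / epsilon / all alike)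
- isomer of the product at the end, in percent of the starting material charged, alpha
- isomer of the product at the end, in percent of the starting material charged, theta
- isomer of the product at the end, in percent of the starting material charged, eta
- isomer of the product at the end, in percent of the starting material charged, epsilon

Three numbers might matter. The split between target and isomer moves each answer point for point, but it cannot separate the flasks; the last readings of maple, larch and elm put the isomer share at 47.7 %. Turnover matters less: larch's readings, scaled by enzyme, give 3.37 min for a whole charge at 28 µM, shorter than the 25 min feed, so fed starting material should not pile up in theta.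

The third number is the relaxation rate. The larch deficit from the share shrinks between 6.00 min and 15.0 min at 0.210 /min, a reading with its scatter; scaled to 28 µM, this gives a half-life of 1.65 min.

Putting the share back in tests its assumption of equilibrium. The free half-lives, relaxation half-lives between the last arrival of target and the end, number 9.10 in theta. Alpha receives enough second substrate at 19.2 min, leaving 12.6, more. Even with the whole share missing when theta's count starts, the tail is 0.087 percentage points, below the margin. The margin needs 4.99 half-lives, so the half-life could be 1.82 times as long. This reckoning therefore expects the flasks alike near the share.

The forecast gave 48.3 %, 48.3 %, 48.3 % and 48.3 %, all alike, slightly above that share: “Isomer lags while substrate ties up the enzyme, then relaxes once free enzyme returns.”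

The flasks give alpha 47.4 %, theta 47.4 %, eta 47.4 % and epsilon 47.4 %: all alike.

    starting material + free enzyme ⇌ first complex (K = 460 /M, k = 5200 /M/s)
    first complex → loaded enzyme + first product (k = 20.0 /s)
    second substrate + loaded enzyme ⇌ second complex (K = 10.0 /M, k = 1900 /M/s)
    second complex → free enzyme + target (k = 240 /s)
    target + free enzyme ⇌ isomer of the product + free enzyme, rate k5*[free enzyme]*[target] forward; the back reaction follows from the equilibrium constant (K = 0.900, k = 160 /M/s)

In epsilon, 97 % of the turnover of starting material with free enzyme lay behind it after 4.00 min. In theta, at the end of the feed, 25.0 min, isomer stood at 43.0 % and free enzyme at 82.3 % of the catalyst charged; at the asked time, 40.0 min, after the 9.10 free half-lives, isomerisation of target had carried isomer to 47.4 %. The neighbour charged with 0.21 M of starting material has not begun that count at 40.0 min: second substrate stands at 0 %, free enzyme at 0 %, loaded enzyme at 100 %, and isomer at 0.953 %.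

The readings are simulated with made-up constants; noise was put on by code.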